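**Retrosynthetic overview**
1. Target 24 comes from water opening of the 6,19-anhydride 23. Ring D (C13–C16) comes from a 5-exo vinyl-radical closure of the 2-bromoallyl enone 22.
2. The C6 carboxyl comes from an exocyclic C5=C6 methylene by epoxidation/Meinwald shift, lactol formation with the C19 acid, then oxidation.
3. C9–C10 and the C8 quaternary centre come from a tandem anionic oxy-Cope/enolate allylation of dienol 14, in which C6–C7 breaks as C9–C10 forms.
4. Dienol 14 comes from an NHK union of ring A aldehyde 10 (C4 set by valine-enamine methylation of 1) with ring C iodide 13 (from cyclohexane-1,3-dione).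
5. Ring order: A and C are bought as rings, D closes last, and B is never closed because its six carbons meet only as the chair transition state of the Cope step.

Assumption: ent-kaurane atom numbers are used as locants, and the (S)-valine enamine/HMPA protocol is taken to give the (R)-quaternary ester; if the sense is opposite, (R)-valine tert-butyl ester is used with no other change.

Step 1
Reactants: 1 tert-butyl 2-oxocyclohexane-1-carboxylate; 2 L-valine tert-butyl ester
Product: 3 tert-butyl 2-{[(2S)-1-tert-butoxy-3-methyl-1-oxobutan-2-yl]amino}cyclohex-1-ene-1-carboxylate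
Conditions: cat. BF3·OEt2, PhH, Dean–Stark, reflux
Reagents that add atoms: none
Why: Enamine condensation of the β-keto ester with the amine gives the H-bonded enamino ester and installs the auxiliary, with no new stereocentre.

Step 2
Reactants: 3 enamino ester
Product: 5 tert-butyl (1R)-1-methyl-2-oxocyclohexane-1-carboxylate, via methylated ketimine 4 (not isolated)
Conditions: LDA, PhMe, HMPA (1 equiv), −78 °C; MeI, −78 to −55 °C; then 10% aq citric acid, 23 °C
Reagents that add atoms: methyl iodide, CI; water, O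
Why: In this auxiliary-controlled lithio-enamine (aza-enolate) alkylation the chelated valine isopropyl group shields one face, so MeI sets C4 as R, and mild imine hydrolysis spares both tert-butyl esters.

Step 3
Reactants: 5 tert-butyl (1R)-1-methyl-2-oxocyclohexane-1-carboxylate
Product: 6 tert-butyl (1R)-1,3-dimethyl-2-oxocyclohexane-1-carboxylate (C3 epimers)
Conditions: LDA, THF, −78 °C; MeI, −78 to 0 °C
Reagents that add atoms: methyl iodide, CI
Why: Enolate alkylation at the only enolisable α-carbon brings in C20, and the new centre is erased in step 4, so its configuration does not matter.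

Step 4
Reactants: 6 tert-butyl (1R)-1,3-dimethyl-2-oxocyclohexane-1-carboxylate
Product: 7 tert-butyl (1R)-1,3-dimethyl-2-(trifluoromethylsulfonyloxy)cyclohex-2-ene-1-carboxylate
Conditions: KHMDS, THF, −78 to 0 °C; PhNTf2
Reagents that add atoms: N-phenylbis(trifluoromethanesulfonimide), O=S(=O)(N(c1ccccc1)S(=O)(=O)C(F)(F)F)C(F)(F)F
Why: Enol triflate formation can occur only towards C10 because C4 is quaternary, which gives the tetrasubstituted C5=C10 alkene and leaves C4 untouched.

Step 5
Reactants: 7 enol triflate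
Product: 8 tert-butyl (1R)-1,3-dimethyl-2-(prop-2-en-1-yl)cyclohex-2-ene-1-carboxylate
Conditions: allylSnBu3, Pd2(dba)3 (cat.), AsPh3, LiCl, NMP, 60 °C
Reagents that add atoms: allyltributylstannane, C=CC[Sn](CCCC)(CCCC)CCCC
Why: Stille coupling under soft-ligand conditions works on hindered 2,6,6-trisubstituted cyclohexenyl triflates and brings in C6 and C7.

Step 6
Reactants: 8 skipped diene
Product: 10 tert-butyl (1R)-1,3-dimethyl-2-(2-oxoethyl)cyclohex-2-ene-1-carboxylate, via vicinal diol 9 (not isolated)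
Conditions: OsO4 (2 mol %), NaIO4, 2,6-lutidine, dioxane/H2O 3:1, 23 °C
Reagents that add atoms: sodium periodate, [Na+].[O-]I(=O)(=O)=O; water, O
Why: Lemieux–Johnson cleavage takes only the monosubstituted alkene, because the tetrasubstituted ring alkene is inert, and the buffered medium keeps the β,γ-unsaturated aldehyde out of conjugation.

Step 7
Reactants: 11 cyclohexane-1,3-dione
Product: 12 3-iodocyclohex-2-en-1-one
Conditions: PPh3, I2, Et3N, MeCN, 23 to 80 °C
Reagents that add atoms: iodine, II
Why: Phosphonium activation of the vinylogous acid followed by addition–elimination of iodide gives the β-iodo enone.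

Step 8
Reactants: 12 3-iodocyclohex-2-en-1-one
Product: 13 tert-butyl[(5-iodocyclohexa-1,5-dien-1-yl)oxy]dimethylsilane
Conditions: LDA, THF, −78 °C; TBSOTf, −78 °C
Reagents that add atoms: tert-butyldimethylsilyl triflate, CC(C)(C)[Si](C)(C)OS(=O)(=O)C(F)(F)F
Why: Kinetic α′-deprotonation and O-silylation mask the C11 ketone as a cross-conjugated silyl dienol ether whose C11=C12 position is later needed for enone formation.

Step 9
Reactants: 10 ring A aldehyde; 13 ring C iodide
Product: 14 tert-butyl (1R)-2-{2-[3-(tert-butyldimethylsilyloxy)cyclohexa-1,3-dien-1-yl]-2-hydroxyethyl}-1,3-dimethylcyclohex-2-ene-1-carboxylate (both C7 epimers)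
Conditions: CrCl2 (4 equiv), NiCl2 (2 mol %), DMF, 23 °C
Reagents that add atoms: none
Why: The non-basic Nozaki–Hiyama–Kishi coupling adds the vinyl iodide to the easily enolised aldehyde while tolerating the ester and silyl enol ether, and the C7 carbinol centre it creates is destroyed in step 10.

Step 10
Reactants: 14 dienol
Product: 16 tert-butyl (1R,3S)-3-[(1S,6R)-6-(2-bromoprop-2-en-1-yl)-2-(tert-butyldimethylsilyloxy)-6-formylcyclohex-2-en-1-yl]-1,3-dimethyl-2-methylidenecyclohexane-1-carboxylate, via potassium enolate 15 (not isolated)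
Conditions: KH (1.1 equiv), 18-crown-6, THF, 0 to 50 °C; then 2,3-dibromopropene, −78 to 0 °C
Reagents that add atoms: 2,3-dibromopropene, C=C(Br)CBr
Why: The anionic oxy-Cope rearrangement runs through the chair that maps onto an ent-kaurane B ring (C20 and H9 pseudo-axial and anti), on the alkene face opposite the pseudo-axial CO2tBu, which sets C10 and C9, and the aldehyde enolate is then allylated anti to the ring A group on C9, which sets C8 (any O-allyl ether converges on 16 by Claisen rearrangement).

Step 11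
Reactants: 16 silyl enol ether aldehyde
Product: 17 tert-butyl (1R,3S)-3-[(1S,6R)-6-(2-bromoprop-2-en-1-yl)-6-formyl-2-oxocyclohex-3-en-1-yl]-1,3-dimethyl-2-methylidenecyclohexane-1-carboxylate
Conditions: Pd(OAc)2 (1.1 equiv), MeCN, 23 °C
Reagents that add atoms: none
Why: Saegusa–Ito oxidation of the regiodefined C11=C12 silyl enol ether gives the C12=C13 enone under neutral conditions, so C9 is not epimerised and the vinyl bromide and aldehyde survive.

Step 12
Reactants: 17 enone
Product: 19 tert-butyl (1R,2S,3R)-3-[(1S,6R)-6-(2-bromoprop-2-en-1-yl)-6-formyl-2-oxocyclohex-3-en-1-yl]-2-formyl-1,3-dimethylcyclohexane-1-carboxylate, via spiro-epoxide 18 (not isolated)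
Conditions: DMDO, acetone/CH2Cl2, 0 °C; evaporate; BF3·OEt2, CH2Cl2, −78 °C
Reagents that add atoms: dimethyldioxirane, CC1(C)OO1
Why: C5=C6 is the only electron-rich alkene (the enone and vinyl bromide are deactivated), and the Meinwald rearrangement of the 2,2-disubstituted epoxide (1,2-hydride shift to the tertiary C5 cation) gives the C6 aldehyde, whose C5 centre settles in the equatorial 5β-H form here or in step 13.

Step 13
Reactants: 19 dialdehyde ester
Product: 21 6-hydroxy-19,6-lactone (pseudo-acid form of 20; cis-fused; C6 epimers), via aldehyde acid 20 (not isolated)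
Conditions: TFA/CH2Cl2 1:4, 0 to 23 °C
Reagents that add atoms: none
Why: Acidolysis of the tert-butyl ester frees the C19 acid before any acid-sensitive exocyclic alkene exists, and ring–chain tautomerism traps only the C5 epimer whose CHO is cis to C19, which fixes C5 as S under thermodynamic control.

Step 14
Reactants: 21 pseudo-acid lactol
Product: 22 cis-fused 6,19-anhydride (4R,5S,10S) carrying the (1S,6R)-6-(2-bromoprop-2-en-1-yl)-6-formyl-2-oxocyclohex-3-en-1-yl group on C10
Conditions: DMP, CH2Cl2, 23 °C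
Reagents that add atoms: none
Why: Dess–Martin oxidation converts the lactol C–H into the anhydride carbonyl and leaves the C7 aldehyde untouched, which differentiates C6 (acid level) from C7 (aldehyde level).

Step 15
Reactants: 22 bromoallyl enone anhydride
Product: 23 ent-7,11-dioxo-6,7-secokaur-16-ene-6,19-dioic 6,19-anhydride (11-oxofujenal)
Conditions: Bu3SnH (1.3 equiv, syringe pump), AIBN (cat.), PhH (0.01 M), 80 °C
Reagents that add atoms: none
Why: A 5-exo-trig vinyl-radical cyclisation onto the enone β-carbon C13 closes the bicyclo[3.2.1]octane and gives the exocyclic methylene directly, and C13 can form only on the face that carries the axial C15 tether, so it is set by C8.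

Step 16
Reactants: 23 11-oxofujenal
Product: 24 ent-7,11-dioxo-6,7-secokaur-16-ene-6,19-dioic acid (4R,5S,8R,9S,10S,13S), the target
Conditions: H2O/THF 1:3, pyridine (5 equiv), 23 °C; cold pH 3 citrate wash, concentrate below 25 °C
Reagents that add atoms: water, O
Why: Pyridine-catalysed anhydride hydrolysis is mild enough that C9 (α to the ketone) and C5 are not epimerised and the aldehyde and alkene are untouched.

**Compound list**
1 | tert-butyl 2-oxocyclohexane-1-carboxylate | O=C1CCCCC1C(=O)OC(C)(C)C | starting material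
2 | L-valine tert-butyl ester | CC(C)[C@H](N)C(=O)OC(C)(C)C | starting material
3 | tert-butyl 2-{[(2S)-1-tert-butoxy-3-methyl-1-oxobutan-2-yl]amino}cyclohex-1-ene-1-carboxylate | CC(C)[C@H](NC1=C(C(=O)OC(C)(C)C)CCCC1)C(=O)OC(C)(C)C | intermediate
4 | tert-butyl (1R)-2-{[(2S)-1-tert-butoxy-3-methyl-1-oxobutan-2-yl]imino}-1-methylcyclohexane-1-carboxylate | CC(C)[C@H](N=C1CCCC[C@@]1(C)C(=O)OC(C)(C)C)C(=O)OC(C)(C)C | intermediate (not isolated)
5 | tert-butyl (1R)-1-methyl-2-oxocyclohexane-1-carboxylate | O=C1CCCC[C@@]1(C)C(=O)OC(C)(C)C | intermediate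
6 | tert-butyl (1R)-1,3-dimethyl-2-oxocyclohexane-1-carboxylate (C3 epimers) | O=C1C(C)CCC[C@@]1(C)C(=O)OC(C)(C)C | intermediate
7 | tert-butyl (1R)-1,3-dimethyl-2-(trifluoromethylsulfonyloxy)cyclohex-2-ene-1-carboxylate | CC1=C(OS(=O)(=O)C(F)(F)F)[C@](C)(C(=O)OC(C)(C)C)CCC1 | intermediate
8 | tert-butyl (1R)-1,3-dimethyl-2-(prop-2-en-1-yl)cyclohex-2-ene-1-carboxylate | CC1=C(CC=C)[C@](C)(C(=O)OC(C)(C)C)CCC1 | intermediate
9 | tert-butyl (1R)-2-(2,3-dihydroxypropyl)-1,3-dimethylcyclohex-2-ene-1-carboxylate | CC1=C(CC(O)CO)[C@](C)(C(=O)OC(C)(C)C)CCC1 | intermediate (not isolated)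
10 | tert-butyl (1R)-1,3-dimethyl-2-(2-oxoethyl)cyclohex-2-ene-1-carboxylate | CC1=C(CC=O)[C@](C)(C(=O)OC(C)(C)C)CCC1 | intermediate
11 | cyclohexane-1,3-dione | O=C1CCCC(=O)C1 | starting material
12 | 3-iodocyclohex-2-en-1-one | O=C1C=C(I)CCC1 | intermediate
13 | tert-butyl[(5-iodocyclohexa-1,5-dien-1-yl)oxy]dimethylsilane | CC(C)(C)[Si](C)(C)OC1=CCCC(I)=C1 | intermediate
14 | tert-butyl (1R)-2-{2-[3-(tert-butyldimethylsilyloxy)cyclohexa-1,3-dien-1-yl]-2-hydroxyethyl}-1,3-dimethylcyclohex-2-ene-1-carboxylate (C7 epimers) | CC1=C(CC(O)C2=CC(O[Si](C)(C)C(C)(C)C)=CCC2)[C@](C)(C(=O)OC(C)(C)C)CCC1 | intermediate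
15 | potassium enolate of the C7 aldehyde after [3,3] shift (C7=C8 enolate, C5=C6 methylene, 9β-H, 10α-methyl) | [K+].[O-]C=C1CCC=C(O[Si](C)(C)C(C)(C)C)[C@H]1[C@]2(C)CCC[C@@](C)(C(=O)OC(C)(C)C)C2=C | intermediate (not isolated)
16 | tert-butyl (1R,3S)-3-[(1S,6R)-6-(2-bromoprop-2-en-1-yl)-2-(tert-butyldimethylsilyloxy)-6-formylcyclohex-2-en-1-yl]-1,3-dimethyl-2-methylidenecyclohexane-1-carboxylate | C=C(Br)C[C@]1(C=O)CCC=C(O[Si](C)(C)C(C)(C)C)[C@H]1[C@]2(C)CCC[C@@](C)(C(=O)OC(C)(C)C)C2=C | intermediate
17 | tert-butyl (1R,3S)-3-[(1S,6R)-6-(2-bromoprop-2-en-1-yl)-6-formyl-2-oxocyclohex-3-en-1-yl]-1,3-dimethyl-2-methylidenecyclohexane-1-carboxylate | C=C(Br)C[C@]1(C=O)CC=CC(=O)[C@H]1[C@]2(C)CCC[C@@](C)(C(=O)OC(C)(C)C)C2=C | intermediate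
18 | 5,6-epoxide of 17 (spiro-oxirane at C5, epimers) | C=C(Br)C[C@]1(C=O)CC=CC(=O)[C@H]1[C@]2(C)CCC[C@@](C)(C(=O)OC(C)(C)C)C23CO3 | intermediate (not isolated)
19 | tert-butyl (1R,2S,3R)-3-[(1S,6R)-6-(2-bromoprop-2-en-1-yl)-6-formyl-2-oxocyclohex-3-en-1-yl]-2-formyl-1,3-dimethylcyclohexane-1-carboxylate | C=C(Br)C[C@]1(C=O)CC=CC(=O)[C@H]1[C@]2(C)CCC[C@@](C)(C(=O)OC(C)(C)C)[C@H]2C=O | intermediate
20 | (1R,2S,3R)-3-[(1S,6R)-6-(2-bromoprop-2-en-1-yl)-6-formyl-2-oxocyclohex-3-en-1-yl]-2-formyl-1,3-dimethylcyclohexane-1-carboxylic acid | C=C(Br)C[C@]1(C=O)CC=CC(=O)[C@H]1[C@]2(C)CCC[C@@](C)(C(=O)O)[C@H]2C=O | intermediate (not isolated)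
21 | pseudo-acid of 20: cis-fused γ-lactone C19(=O)–O–C6H(OH), C6 epimers | C=C(Br)C[C@]1(C=O)CC=CC(=O)[C@H]1[C@]2(C)CCC[C@@]3(C)C(=O)OC(O)[C@@H]23 | intermediate
22 | cis-fused 6,19-anhydride bearing the bromoallyl formyl cyclohexenone on C10 | C=C(Br)C[C@]1(C=O)CC=CC(=O)[C@H]1[C@]2(C)CCC[C@@]3(C)C(=O)OC(=O)[C@@H]23 | intermediate
23 | ent-7,11-dioxo-6,7-secokaur-16-ene-6,19-dioic 6,19-anhydride (11-oxofujenal) | C=C1C[C@]2(C=O)C[C@H]1CC(=O)[C@H]2[C@]3(C)CCC[C@@]4(C)C(=O)OC(=O)[C@@H]34 | intermediate
24 | ent-7,11-dioxo-6,7-secokaur-16-ene-6,19-dioic acid (4R,5S,8R,9S,10S,13S) | C=C1C[C@]2(C=O)C[C@H]1CC(=O)[C@H]2[C@]1(C)CCC[C@@](C)(C(=O)O)[C@H]1C(=O)O | target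

**Step count and risks**

Total step count: 16. Longest linear sequence: 14 (steps 1–6 and 9–16).

The three steps most likely to fail are 10, 12 and 15.

For step 10 there are two risks. The C4 ester alone may not differentiate the two chair transition states well for both C7 epimers. The slower epimer may also be diverted into silyl transfer, lactonisation onto the ester, or fragmentation. The fallback replaces substrate control by chirality transfer from a defined carbinol. It sets out from 14 and comes back at 16.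
- Compound 14 is oxidised with DMP to tert-butyl (1R)-2-{2-[3-(tert-butyldimethylsilyloxy)cyclohexa-1,3-dien-1-yl]-2-oxoethyl}-1,3-dimethylcyclohex-2-ene-1-carboxylate F1.
- F1 is reduced with (S)-Me-CBS and catecholborane at −78 °C to the single (7R)-epimer of 14, F2.
- In F2 the alkoxide sits pseudo-equatorial in the desired chair, reinforces the C4 bias and gives the E-enolate remote from the silyl group. F2 then passes through 15 to 16 as in the main route.

For step 12 the risk is that the cationic Meinwald shift is diverted by Wagner–Meerwein migration from the flanking quaternary carbons or by capture by the neighbouring carbonyls. The fallback is radical, not cationic. It sets out from the isolated epoxide 18 and comes back at 19.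
- Titanocene(III) (Cp2TiCl2, Mn, collidine hydrochloride, 1,4-cyclohexadiene) opens the epoxide homolytically to the tertiary C5 radical.
- This radical takes up hydrogen from the open β face and gives tert-butyl (1R,2S,3R)-3-[(1S,6R)-6-(2-bromoprop-2-en-1-yl)-6-formyl-2-oxocyclohex-3-en-1-yl]-2-(hydroxymethyl)-1,3-dimethylcyclohexane-1-carboxylate F3.
- DMP oxidation of F3 gives 19.

For step 15 the risk is direct reduction of the vinyl radical, because cyclisation needs the conformer with C15 and ring A both axial. The fallback replaces the radical by a two-electron organometallic 1,4-addition. It sets out from 22 and comes back at 23.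
- Miyaura borylation (B2pin2, PdCl2(dppf), KOAc, dioxane) gives the 2-(pinacolboryl)allyl analogue of 22, F4.
- F4 is closed by Rh(I)-catalysed intramolecular conjugate addition ([Rh(cod)OH]2, dioxane with 2 equiv water, 50 °C).
- Any anhydride opened in this pot is simply carried into step 16.

**Further compounds**
F1 | step 10 | tert-butyl (1R)-2-{2-[3-(tert-butyldimethylsilyloxy)cyclohexa-1,3-dien-1-yl]-2-oxoethyl}-1,3-dimethylcyclohex-2-ene-1-carboxylate | CC1=C(CC(=O)C2=CC(O[Si](C)(C)C(C)(C)C)=CCC2)[C@](C)(C(=O)OC(C)(C)C)CCC1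
F2 | step 10 | tert-butyl (1R)-2-{(2R)-2-[3-(tert-butyldimethylsilyloxy)cyclohexa-1,3-dien-1-yl]-2-hydroxyethyl}-1,3-dimethylcyclohex-2-ene-1-carboxylate | CC1=C(C[C@@H](O)C2=CC(O[Si](C)(C)C(C)(C)C)=CCC2)[C@](C)(C(=O)OC(C)(C)C)CCC1
F3 | step 12 | tert-butyl (1R,2S,3R)-3-[(1S,6R)-6-(2-bromoprop-2-en-1-yl)-6-formyl-2-oxocyclohex-3-en-1-yl]-2-(hydroxymethyl)-1,3-dimethylcyclohexane-1-carboxylate | C=C(Br)C[C@]1(C=O)CC=CC(=O)[C@H]1[C@]2(C)CCC[C@@](C)(C(=O)OC(C)(C)C)[C@H]2CO
F4 | step 15 | 2-(4,4,5,5-tetramethyl-1,3,2-dioxaborolan-2-yl)allyl analogue of anhydride 22 | C=C(B1OC(C)(C)C(C)(C)O1)C[C@]2(C=O)CC=CC(=O)[C@H]2[C@]3(C)CCC[C@@]4(C)C(=O)OC(=O)[C@@H]34
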